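**Plan**
1. Retrosynthesis: after removing the O3 silyl group, the C14'–C15' sp2–sp2 bond and the C13'–CH3 bond are cut together, giving C18 pentaenyne 11, Me3Al and C21 dienyl iodide 30. The enabling feature is the trisubstituted C13'(CH3)=C14'H alkene next to that bond, with its methyl cis to C15': the signature of a syn-methylmetalation of a terminal alkyne.
2. The ψ half is grown from 6-methylhept-5-en-1-yne by two earlier rounds of the same methylalumination/Pd coupling with a C4 iodoenyne, so the C5' and C9' methyls enter the same way.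
3. The fused 2,5-dihydrofuran (O–C8–C7=C6–C5 on the cyclohexane C1–C6) is opened to a 5-hydroxy-6,7-allene. The allene comes from an alkynyl 5,6-epoxide (temporary ring), the epoxide from an allylic alcohol, and the ring from (4R,6R)-actinol.
4. Forward order: cyclohexane (bought) → oxirane → allene → dihydrofuran → C15 enal → C20 trienal → C21 iodide; then union with the ψ chain and desilylation.
5. Stereochemistry: C3 from actinol; C5 (and C6 of the oxirane) from Sharpless epoxidation with D-(−)-tartrate; the allene axis from syn-SN2' hydride delivery; C8 by axis-to-centre transfer in the cyclisation. Alkene geometry comes from syn-carbometalation, Takai and HWE olefinations and stereoretentive couplings.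

Key step: step 23

Remark: the target is read as all-E (3S,5R,8S)-5,8-epoxy-5,8-dihydro-β,ψ-caroten-3-ol (carotenoid numbering is used in the text); all polyene steps are run under argon with exclusion of light.

**Route**

Step 1
Reactants: 1 3-(trimethylsilyl)prop-2-ynal
Product: 2 (E)-(4-iodobut-3-en-1-yn-1-yl)trimethylsilane
Conditions: CrCl2 (6 equiv), CHI3 (2 equiv), THF, 0 °C → rt, dark
Reagents that add atoms: iodoform, IC(I)I
Why: Takai olefination; the gem-dichromium iodocarbenoid adds to the aldehyde and eliminates to the (E)-iodoalkene.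

Step 2
Reactants: 3 6-methylhept-5-en-2-one
Product: 5 6-methylhept-5-en-1-yne, via enol phosphate 4 (not isolated)
Conditions: LDA (1.1 equiv), THF, −78 °C; ClP(O)(OEt)2, −78 °C → rt; LDA (2.3 equiv), −78 °C → rt; H2O
Reagents that add atoms: none
Why: Methyl ketone to terminal alkyne by O-phosphorylation of the kinetic terminal enolate and β-elimination of the enol phosphate with LDA.

Step 3
Reactants: 5 6-methylhept-5-en-1-yne; 2 (E)-(4-iodobut-3-en-1-yn-1-yl)trimethylsilane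
Product: 7 trimethyl[(3E,5E)-6,10-dimethylundeca-3,5,9-trien-1-yn-1-yl]silane, via alkenylalane 6 (not isolated)
Conditions: Me3Al (2 equiv), Cp2ZrCl2 (0.25 equiv), CH2Cl2, 23 °C; evaporate; then 2, ZnCl2 (1 equiv), Pd2(dba)3 (2.5 mol %), P(2-furyl)3 (10 mol %), THF–DMF, 23 °C
Reagents that add atoms: trimethylaluminium, C[Al](C)C
Why: Zr-catalysed syn-methylalumination of the terminal alkyne followed by Pd/Zn-catalysed Negishi coupling with retention should give the 5'E trisubstituted alkene and keep the E-iodoalkene geometry.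

Step 4
Reactants: 7 trimethyl[(3E,5E)-6,10-dimethylundeca-3,5,9-trien-1-yn-1-yl]silane
Product: 8 (3E,5E)-6,10-dimethylundeca-3,5,9-trien-1-yne
Conditions: K2CO3 (cat.), MeOH, 23 °C
Reagents that add atoms: none
Why: Methoxide-mediated protodesilylation of an alkynylsilane leaves the polyene untouched.

Step 5
Reactants: 8 (3E,5E)-6,10-dimethylundeca-3,5,9-trien-1-yne; 2 (E)-(4-iodobut-3-en-1-yn-1-yl)trimethylsilane
Product: 10 trimethyl[(3E,5E,7E,9E)-6,10,14-trimethylpentadeca-3,5,7,9,13-pentaen-1-yn-1-yl]silane, via alkenylalane 9 (not isolated)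
Conditions: Me3Al (2 equiv), Cp2ZrCl2 (0.25 equiv), CH2Cl2, 23 °C; evaporate; then 2, ZnCl2, Pd2(dba)3 (2.5 mol %), P(2-furyl)3 (10 mol %), THF–DMF, 23 °C
Reagents that add atoms: trimethylaluminium, C[Al](C)C
Why: Second round of syn-methylalumination/Negishi coupling, now on a conjugated enyne, should set the 9'E alkene and add the C11'–C14' unit.

Step 6
Reactants: 10 trimethyl[(3E,5E,7E,9E)-6,10,14-trimethylpentadeca-3,5,7,9,13-pentaen-1-yn-1-yl]silane
Product: 11 (3E,5E,7E,9E)-6,10,14-trimethylpentadeca-3,5,7,9,13-pentaen-1-yne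
Conditions: K2CO3 (cat.), MeOH–THF, 23 °C
Reagents that add atoms: none
Why: Protodesilylation of the alkynylsilane frees the terminal alkyne needed for the key step.

Step 7
Reactants: 12 ethyl 3-oxobutanoate
Product: 13 ethyl (2E)-3-{[(trifluoromethyl)sulfonyl]oxy}but-2-enoate
Conditions: Tf2O, aq. Me4NOH, hexanes, 5–10 °C
Reagents that add atoms: triflic anhydride, O=S(=O)(OS(=O)(=O)C(F)(F)F)C(F)(F)F
Why: O-triflation of the non-chelated ammonium enolate of a β-keto ester should give the E enol triflate (OTf trans to the ester).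

Step 8
Reactants: 14 (4R,6R)-4-hydroxy-2,2,6-trimethylcyclohexan-1-one
Product: 15 (4R,6R)-4-[(tert-butyldimethylsilyl)oxy]-2,2,6-trimethylcyclohexan-1-one
Conditions: TBSCl, imidazole, DMF, 23 °C
Reagents that add atoms: tert-butyldimethylsilyl chloride, CC(C)(C)[Si](C)(C)Cl
Why: Silylation of the secondary alcohol protects O3 for the whole route without touching the stereocentre.

Step 9
Reactants: 15 (4R,6R)-4-[(tert-butyldimethylsilyl)oxy]-2,2,6-trimethylcyclohexan-1-one
Product: 16 (4R)-4-[(tert-butyldimethylsilyl)oxy]-2,6,6-trimethylcyclohex-1-en-1-yl trifluoromethanesulfonate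
Conditions: LDA, THF, −78 °C; PhNTf2, −78 → 0 °C
Reagents that add atoms: N-phenylbis(trifluoromethanesulfonimide), O=S(=O)(N(c1ccccc1)S(=O)(=O)C(F)(F)F)C(F)(F)F
Why: Only the C6 methine is enolisable, so enolate O-triflation is regiospecific; the C6 centre is erased on purpose and C4 is untouched.

Step 10
Reactants: 16 (4R)-4-[(tert-butyldimethylsilyl)oxy]-2,6,6-trimethylcyclohex-1-en-1-yl trifluoromethanesulfonate
Product: 17 methyl (4R)-4-[(tert-butyldimethylsilyl)oxy]-2,6,6-trimethylcyclohex-1-ene-1-carboxylate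
Conditions: CO (1 atm), Pd(OAc)2 (5 mol %), PPh3 (10 mol %), Et3N, MeOH–DMF, 50 °C
Reagents that add atoms: carbon monoxide, [C-]#[O+]; methanol, CO
Why: Pd-catalysed methoxycarbonylation of an enol triflate installs C7 on the tetrasubstituted alkene.

Step 11
Reactants: 17 methyl (4R)-4-[(tert-butyldimethylsilyl)oxy]-2,6,6-trimethylcyclohex-1-ene-1-carboxylate
Product: 18 [(4R)-4-[(tert-butyldimethylsilyl)oxy]-2,6,6-trimethylcyclohex-1-en-1-yl]methanol
Conditions: DIBAL-H (2.5 equiv), CH2Cl2, −78 °C; Rochelle salt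
Reagents that add atoms: none
Why: 1,2-Reduction of the enoate gives the allylic alcohol needed to direct the epoxidation.

Step 12
Reactants: 18 [(4R)-4-[(tert-butyldimethylsilyl)oxy]-2,6,6-trimethylcyclohex-1-en-1-yl]methanol
Product: 19 [(1R,4S,6R)-4-[(tert-butyldimethylsilyl)oxy]-2,2,6-trimethyl-7-oxabicyclo[4.1.0]heptan-1-yl]methanol
Conditions: Ti(OiPr)4 (1 equiv), D-(−)-diethyl tartrate (1.2 equiv), t-BuOOH (2 equiv), 4 Å MS, CH2Cl2, −20 °C
Reagents that add atoms: tert-butyl hydroperoxide, CC(C)(C)OO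
Why: Sharpless asymmetric epoxidation, in which the Ti/D-(−)-tartrate complex delivers oxygen to the alkene face trans to the C4 silyloxy group under reagent control and so sets both oxirane centres (5R,6R in carotenoid numbering).

Step 13
Reactants: 19 [(1R,4S,6R)-4-[(tert-butyldimethylsilyl)oxy]-2,2,6-trimethyl-7-oxabicyclo[4.1.0]heptan-1-yl]methanol
Product: 20 (1S,4S,6R)-4-[(tert-butyldimethylsilyl)oxy]-2,2,6-trimethyl-7-oxabicyclo[4.1.0]heptane-1-carbaldehyde
Conditions: TPAP (5 mol %), NMO, 4 Å MS, CH2Cl2, 23 °C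
Reagents that add atoms: none
Why: Ley–Griffith oxidation of the primary alcohol under neutral conditions gives a non-enolisable epoxy aldehyde.

Step 14
Reactants: 20 (1S,4S,6R)-4-[(tert-butyldimethylsilyl)oxy]-2,2,6-trimethyl-7-oxabicyclo[4.1.0]heptane-1-carbaldehyde
Product: 21 tert-butyl{[(1R,4S,6R)-1-ethynyl-2,2,6-trimethyl-7-oxabicyclo[4.1.0]heptan-4-yl]oxy}dimethylsilane
Conditions: dimethyl (1-diazo-2-oxopropyl)phosphonate, K2CO3, MeOH, 0 → 23 °C
Reagents that add atoms: dimethyl (1-diazo-2-oxopropyl)phosphonate, CC(=O)C(=[N+]=[N-])P(=O)(OC)OC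
Why: Ohira–Bestmann homologation turns the aldehyde into the terminal alkyne (C7≡C8) without touching the oxirane centres.

Step 15
Reactants: 21 tert-butyl{[(1R,4S,6R)-1-ethynyl-2,2,6-trimethyl-7-oxabicyclo[4.1.0]heptan-4-yl]oxy}dimethylsilane; 13 ethyl (2E)-3-{[(trifluoromethyl)sulfonyl]oxy}but-2-enoate
Product: 22 ethyl (2E)-5-[(1R,4S,6R)-4-[(tert-butyldimethylsilyl)oxy]-2,2,6-trimethyl-7-oxabicyclo[4.1.0]heptan-1-yl]-3-methylpent-2-en-4-ynoate
Conditions: Pd(PPh3)4 (5 mol %), CuI (10 mol %), Et3N, THF, 23 °C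
Reagents that add atoms: none
Why: Sonogashira coupling of the terminal alkyne with the activated enol triflate proceeds with retention and should fix the 9E alkene.

Step 16
Reactants: 22 ethyl (2E)-5-[(1R,4S,6R)-4-[(tert-butyldimethylsilyl)oxy]-2,2,6-trimethyl-7-oxabicyclo[4.1.0]heptan-1-yl]-3-methylpent-2-en-4-ynoate
Product: 23 (2E)-5-[(2R,4S)-4-[(tert-butyldimethylsilyl)oxy]-2-hydroxy-2,6,6-trimethylcyclohexylidene]-3-methylpenta-2,4-dien-1-ol with R allene axis (6R in carotenoid numbering)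
Conditions: DIBAL-H (5 equiv), CH2Cl2, −78 → 0 °C; Rochelle salt
Reagents that add atoms: none
Why: DIBAL-H reduces the ester to the allylic alcohol and, bound to the epoxide oxygen, delivers hydride to C8 on the side of the breaking C6–O bond (syn-SN2' opening of an alkynyl epoxide), which should turn the (5R,6R)-epoxide into the 5R carbinol and the R allene axis.

Step 17
Reactants: 23 (2E)-5-[(2R,4S)-4-[(tert-butyldimethylsilyl)oxy]-2-hydroxy-2,6,6-trimethylcyclohexylidene]-3-methylpenta-2,4-dien-1-ol (R axis)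
Product: 24 (2E)-3-[(2S,6S,7aR)-6-[(tert-butyldimethylsilyl)oxy]-4,4,7a-trimethyl-2,4,5,6,7,7a-hexahydro-1-benzofuran-2-yl]but-2-en-1-ol
Conditions: AuCl3 (2 mol %), THF, 23 °C, dark
Reagents that add atoms: none
Why: Gold π-activation of the C7=C8 allene bond triggers 5-endo attack of the C5 hydroxyl on C8 and protodeauration (cycloisomerisation of an α-hydroxyallene to a 2,5-dihydrofuran), so the R axis should be transferred to C8 as 8S with the side chain cis to the C5 methyl.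

Step 18
Reactants: 24 (2E)-3-[(2S,6S,7aR)-6-[(tert-butyldimethylsilyl)oxy]-4,4,7a-trimethyl-2,4,5,6,7,7a-hexahydro-1-benzofuran-2-yl]but-2-en-1-ol
Product: 25 (2E)-3-[(2S,6S,7aR)-6-[(tert-butyldimethylsilyl)oxy]-4,4,7a-trimethyl-2,4,5,6,7,7a-hexahydro-1-benzofuran-2-yl]but-2-enal
Conditions: MnO2, CH2Cl2, 23 °C
Reagents that add atoms: none
Why: MnO2 oxidises the primary allylic alcohol selectively under neutral conditions.

Step 19
Reactants: 25 (2E)-3-[(2S,6S,7aR)-6-[(tert-butyldimethylsilyl)oxy]-4,4,7a-trimethyl-2,4,5,6,7,7a-hexahydro-1-benzofuran-2-yl]but-2-enal; 26 ethyl (2E)-4-(diethoxyphosphoryl)-3-methylbut-2-enoate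
Product: 27 ethyl (2E,4E,6E)-7-[(2S,6S,7aR)-6-[(tert-butyldimethylsilyl)oxy]-4,4,7a-trimethyl-2,4,5,6,7,7a-hexahydro-1-benzofuran-2-yl]-3-methylocta-2,4,6-trienoate
Conditions: 26, LiHMDS, THF–DMPU, −78 → 0 °C
Reagents that add atoms: none
Why: Horner–Wadsworth–Emmons olefination with the stabilised C5 phosphonate should give the E C11=C12 bond, and the weakly basic anion should leave the γ-centre C8 alone (any 13Z isomer is removed by chromatography).

Step 20
Reactants: 27 ethyl (2E,4E,6E)-7-[(2S,6S,7aR)-6-[(tert-butyldimethylsilyl)oxy]-4,4,7a-trimethyl-2,4,5,6,7,7a-hexahydro-1-benzofuran-2-yl]-3-methylocta-2,4,6-trienoate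
Product: 28 (2E,4E,6E)-7-[(2S,6S,7aR)-6-[(tert-butyldimethylsilyl)oxy]-4,4,7a-trimethyl-2,4,5,6,7,7a-hexahydro-1-benzofuran-2-yl]-3-methylocta-2,4,6-trien-1-ol
Conditions: DIBAL-H (2.5 equiv), CH2Cl2, −78 °C; Rochelle salt
Reagents that add atoms: none
Why: 1,2-Reduction of the trienoate to the allylic alcohol with a neutral work-up spares the allylic ether.

Step 21
Reactants: 28 (2E,4E,6E)-7-[(2S,6S,7aR)-6-[(tert-butyldimethylsilyl)oxy]-4,4,7a-trimethyl-2,4,5,6,7,7a-hexahydro-1-benzofuran-2-yl]-3-methylocta-2,4,6-trien-1-ol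
Product: 29 (2E,4E,6E)-7-[(2S,6S,7aR)-6-[(tert-butyldimethylsilyl)oxy]-4,4,7a-trimethyl-2,4,5,6,7,7a-hexahydro-1-benzofuran-2-yl]-3-methylocta-2,4,6-trienal
Conditions: MnO2, CH2Cl2, 23 °C
Reagents that add atoms: none
Why: Allylic oxidation with MnO2 gives the C20 trienal without acid or base.

Step 22
Reactants: 29 (2E,4E,6E)-7-[(2S,6S,7aR)-6-[(tert-butyldimethylsilyl)oxy]-4,4,7a-trimethyl-2,4,5,6,7,7a-hexahydro-1-benzofuran-2-yl]-3-methylocta-2,4,6-trienal
Product: 30 tert-butyl{[(2S,6S,7aR)-2-[(2E,4E,6E,8E)-9-iodo-6-methylnona-2,4,6,8-tetraen-2-yl]-4,4,7a-trimethyl-2,4,5,6,7,7a-hexahydro-1-benzofuran-6-yl]oxy}dimethylsilane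
Conditions: CrCl2 (8 equiv), CHI3 (3 equiv), THF, 0 → 23 °C, dark
Reagents that add atoms: iodoform, IC(I)I
Why: Takai olefination adds C15' as an (E)-iodoalkene under conditions that leave the silyl ether and the dihydrofuran intact.

Step 23
Reactants: 11 (3E,5E,7E,9E)-6,10,14-trimethylpentadeca-3,5,7,9,13-pentaen-1-yne; 30 tert-butyl{[(2S,6S,7aR)-2-[(2E,4E,6E,8E)-9-iodo-6-methylnona-2,4,6,8-tetraen-2-yl]-4,4,7a-trimethyl-2,4,5,6,7,7a-hexahydro-1-benzofuran-6-yl]oxy}dimethylsilane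
Product: 32 (3S,5R,8S)-5,8-epoxy-5,8-dihydro-β,ψ-caroten-3-yl tert-butyldimethylsilyl ether, via alkenylalane 31 (not isolated)
Conditions: 11 (1.3 equiv), Me3Al (2 equiv), Cp2ZrCl2 (0.3 equiv), (CH2Cl)2, 23 °C; evaporate excess Me3Al; THF; then 30, ZnCl2 (1 equiv), Pd2(dba)3 (2.5 mol %), P(2-furyl)3 (10 mol %), THF–DMF, 23 °C, dark
Reagents that add atoms: trimethylaluminium, C[Al](C)C
Why: Cp2ZrCl2/Me3Al generates a cationic methylzirconium species that adds Me–metal syn across the only terminal alkyne of 11 (Me to C13', metal to C14'; Zr-catalysed methylalumination), and Al→Zn→Pd transmetalation, oxidative addition of 30 and reductive elimination then form C14'–C15' with retention at both alkenyl carbons (Negishi coupling). The closest known reaction type is the tandem carboalumination/Pd–Zn cross-coupling of conjugated enynes with alkenyl halides used for retinoid and carotenoid chains, and steps 3 and 5 rehearse it on the same chain. No ring is closed and no stereocentre is formed; the stereochemical content is the 13'E geometry, fixed by the syn addition that places the new C20' methyl cis to C15', and the 15E geometry carried over from the iodide. The step needs regio- and chemoselectivity for the C13'≡C14' triple bond over the five C=C bonds of 11, which the terminal alkyne secures because only it inserts into the Me–Zr bond at 23 °C. It also needs the doubly allylic C8–O bond and the silyl ether of 30 to survive, which is secured by evaporating excess Me3Al before 30 is added and by running the coupling in THF–DMF, where the Al and Zn centres are saturated by donor solvent.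

Step 24
Reactants: 32 (3S,5R,8S)-5,8-epoxy-5,8-dihydro-β,ψ-caroten-3-yl tert-butyldimethylsilyl ether
Product: 33 (3S,5R,8S)-5,8-epoxy-5,8-dihydro-β,ψ-caroten-3-ol
Conditions: TBAF, THF, 0 → 23 °C, dark
Reagents that add atoms: none
Why: Fluoride cleavage of the silyl ether is basic and non-acidic, so the C8 allylic ether and the polyene should be unaffected.

**Compound list**

1 | 3-(trimethylsilyl)prop-2-ynal | C[Si](C)(C)C#CC=O | starting material
2 | (E)-(4-iodobut-3-en-1-yn-1-yl)trimethylsilane | C[Si](C)(C)C#C/C=C/I | intermediate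
3 | 6-methylhept-5-en-2-one | CC(=O)CCC=C(C)C | starting material
4 | diethyl 6-methylhepta-1,5-dien-2-yl phosphate | C=C(CCC=C(C)C)OP(=O)(OCC)OCC | intermediate (not isolated)
5 | 6-methylhept-5-en-1-yne | C#CCCC=C(C)C | intermediate
6 | [(1E)-2,6-dimethylhepta-1,5-dien-1-yl]dimethylalumane | CC(C)=CCC/C(C)=C/[Al](C)C | intermediate (not isolated)
7 | trimethyl[(3E,5E)-6,10-dimethylundeca-3,5,9-trien-1-yn-1-yl]silane | CC(C)=CCC/C(C)=C/C=C/C#C[Si](C)(C)C | intermediate
8 | (3E,5E)-6,10-dimethylundeca-3,5,9-trien-1-yne | CC(C)=CCC/C(C)=C/C=C/C#C | intermediate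
9 | dimethyl[(1E,3E,5E)-2,6,10-trimethylundeca-1,3,5,9-tetraen-1-yl]alumane | CC(C)=CCC/C(C)=C/C=C/C(C)=C/[Al](C)C | intermediate (not isolated)
10 | trimethyl[(3E,5E,7E,9E)-6,10,14-trimethylpentadeca-3,5,7,9,13-pentaen-1-yn-1-yl]silane | CC(C)=CCC/C(C)=C/C=C/C(C)=C/C=C/C#C[Si](C)(C)C | intermediate
11 | (3E,5E,7E,9E)-6,10,14-trimethylpentadeca-3,5,7,9,13-pentaen-1-yne | CC(C)=CCC/C(C)=C/C=C/C(C)=C/C=C/C#C | intermediate
12 | ethyl 3-oxobutanoate | CCOC(=O)CC(C)=O | starting material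
13 | ethyl (2E)-3-{[(trifluoromethyl)sulfonyl]oxy}but-2-enoate | CCOC(=O)/C=C(C)/OS(=O)(=O)C(F)(F)F | intermediate
14 | (4R,6R)-4-hydroxy-2,2,6-trimethylcyclohexan-1-one | CC1(C)C[C@H](O)C[C@@H](C)C1=O | starting material
15 | (4R,6R)-4-[(tert-butyldimethylsilyl)oxy]-2,2,6-trimethylcyclohexan-1-one | CC1(C)C[C@H](O[Si](C)(C)C(C)(C)C)C[C@@H](C)C1=O | intermediate
16 | (4R)-4-[(tert-butyldimethylsilyl)oxy]-2,6,6-trimethylcyclohex-1-en-1-yl trifluoromethanesulfonate | CC1=C(OS(=O)(=O)C(F)(F)F)C(C)(C)C[C@H](O[Si](C)(C)C(C)(C)C)C1 | intermediate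
17 | methyl (4R)-4-[(tert-butyldimethylsilyl)oxy]-2,6,6-trimethylcyclohex-1-ene-1-carboxylate | COC(=O)C1=C(C)C[C@@H](O[Si](C)(C)C(C)(C)C)CC1(C)C | intermediate
18 | [(4R)-4-[(tert-butyldimethylsilyl)oxy]-2,6,6-trimethylcyclohex-1-en-1-yl]methanol | OCC1=C(C)C[C@@H](O[Si](C)(C)C(C)(C)C)CC1(C)C | intermediate
19 | [(1R,4S,6R)-4-[(tert-butyldimethylsilyl)oxy]-2,2,6-trimethyl-7-oxabicyclo[4.1.0]heptan-1-yl]methanol (oxirane trans to the silyloxy group) | OC[C@@]12O[C@]1(C)C[C@@H](O[Si](C)(C)C(C)(C)C)CC2(C)C | intermediate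
20 | (1S,4S,6R)-4-[(tert-butyldimethylsilyl)oxy]-2,2,6-trimethyl-7-oxabicyclo[4.1.0]heptane-1-carbaldehyde | O=C[C@@]12O[C@]1(C)C[C@@H](O[Si](C)(C)C(C)(C)C)CC2(C)C | intermediate
21 | tert-butyl{[(1R,4S,6R)-1-ethynyl-2,2,6-trimethyl-7-oxabicyclo[4.1.0]heptan-4-yl]oxy}dimethylsilane | C#C[C@@]12O[C@]1(C)C[C@@H](O[Si](C)(C)C(C)(C)C)CC2(C)C | intermediate
22 | ethyl (2E)-5-[(1R,4S,6R)-4-[(tert-butyldimethylsilyl)oxy]-2,2,6-trimethyl-7-oxabicyclo[4.1.0]heptan-1-yl]-3-methylpent-2-en-4-ynoate | CCOC(=O)/C=C(C)/C#C[C@@]12O[C@]1(C)C[C@@H](O[Si](C)(C)C(C)(C)C)CC2(C)C | intermediate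
23 | (2E)-5-[(2R,4S)-4-[(tert-butyldimethylsilyl)oxy]-2-hydroxy-2,6,6-trimethylcyclohexylidene]-3-methylpenta-2,4-dien-1-ol, R allene axis (6R in carotenoid numbering) | [H]C(/C(C)=C/CO)=[C@]=C1C(C)(C)C[C@H](O[Si](C)(C)C(C)(C)C)C[C@@]1(C)O | intermediate
24 | (2E)-3-[(2S,6S,7aR)-6-[(tert-butyldimethylsilyl)oxy]-4,4,7a-trimethyl-2,4,5,6,7,7a-hexahydro-1-benzofuran-2-yl]but-2-en-1-ol | OC/C=C(C)/[C@@H]1C=C2C(C)(C)C[C@H](O[Si](C)(C)C(C)(C)C)C[C@@]2(C)O1 | intermediate
25 | (2E)-3-[(2S,6S,7aR)-6-[(tert-butyldimethylsilyl)oxy]-4,4,7a-trimethyl-2,4,5,6,7,7a-hexahydro-1-benzofuran-2-yl]but-2-enal | O=C/C=C(C)/[C@@H]1C=C2C(C)(C)C[C@H](O[Si](C)(C)C(C)(C)C)C[C@@]2(C)O1 | intermediate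
26 | ethyl (2E)-4-(diethoxyphosphoryl)-3-methylbut-2-enoate (triethyl 3-methyl-4-phosphonocrotonate) | CCOC(=O)/C=C(C)/CP(=O)(OCC)OCC | starting material
27 | ethyl (2E,4E,6E)-7-[(2S,6S,7aR)-6-[(tert-butyldimethylsilyl)oxy]-4,4,7a-trimethyl-2,4,5,6,7,7a-hexahydro-1-benzofuran-2-yl]-3-methylocta-2,4,6-trienoate | CCOC(=O)/C=C(C)/C=C/C=C(\C)[C@@H]1C=C2C(C)(C)C[C@H](O[Si](C)(C)C(C)(C)C)C[C@@]2(C)O1 | intermediate
28 | (2E,4E,6E)-7-[(2S,6S,7aR)-6-[(tert-butyldimethylsilyl)oxy]-4,4,7a-trimethyl-2,4,5,6,7,7a-hexahydro-1-benzofuran-2-yl]-3-methylocta-2,4,6-trien-1-ol | OC/C=C(C)/C=C/C=C(\C)[C@@H]1C=C2C(C)(C)C[C@H](O[Si](C)(C)C(C)(C)C)C[C@@]2(C)O1 | intermediate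
29 | (2E,4E,6E)-7-[(2S,6S,7aR)-6-[(tert-butyldimethylsilyl)oxy]-4,4,7a-trimethyl-2,4,5,6,7,7a-hexahydro-1-benzofuran-2-yl]-3-methylocta-2,4,6-trienal | O=C/C=C(C)/C=C/C=C(\C)[C@@H]1C=C2C(C)(C)C[C@H](O[Si](C)(C)C(C)(C)C)C[C@@]2(C)O1 | intermediate
30 | tert-butyl{[(2S,6S,7aR)-2-[(2E,4E,6E,8E)-9-iodo-6-methylnona-2,4,6,8-tetraen-2-yl]-4,4,7a-trimethyl-2,4,5,6,7,7a-hexahydro-1-benzofuran-6-yl]oxy}dimethylsilane | I/C=C/C=C(C)/C=C/C=C(\C)[C@@H]1C=C2C(C)(C)C[C@H](O[Si](C)(C)C(C)(C)C)C[C@@]2(C)O1 | intermediate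
31 | dimethyl[(1E,3E,5E,7E,9E)-2,6,10,14-tetramethylpentadeca-1,3,5,7,9,13-hexaen-1-yl]alumane | CC(C)=CCC/C(C)=C/C=C/C(C)=C/C=C/C(C)=C/[Al](C)C | intermediate (not isolated)
32 | (3S,5R,8S)-5,8-epoxy-5,8-dihydro-β,ψ-caroten-3-yl tert-butyldimethylsilyl ether (all-E) | CC(C)=CCC/C(C)=C/C=C/C(C)=C/C=C/C(C)=C/C=C/C=C(C)/C=C/C=C(\C)[C@@H]1C=C2C(C)(C)C[C@H](O[Si](C)(C)C(C)(C)C)C[C@@]2(C)O1 | intermediate
33 | (3S,5R,8S)-5,8-epoxy-5,8-dihydro-β,ψ-caroten-3-ol (all-E) | CC(C)=CCC/C(C)=C/C=C/C(C)=C/C=C/C(C)=C/C=C/C=C(C)/C=C/C=C(\C)[C@@H]1C=C2C(C)(C)C[C@H](O)C[C@@]2(C)O1 | target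

**Step count and risks**

Total step count: 24. Longest linear sequence: 17 steps (14 → 33, steps 8–24).

Steps most likely to fail:

1. Step 23. The Al, Zn and Zr Lewis acids present may ionise the doubly allylic C8–O bond of the dihydrofuran, which would lose the C8 configuration or open the ring; carbometalation of the pentaenyne may also be incomplete. Fallback: the two events are separated and the union is done under basic conditions. From 11, the same methylalumination is quenched with I2 to give (1E,3E,5E,7E,9E)-1-iodo-2,6,10,14-tetramethylpentadeca-1,3,5,7,9,13-hexaene F1. From 30, Miyaura borylation (B2pin2, PdCl2(PPh3)2, PPh3, KOPh, toluene, 50 °C) gives the C21 tetraenyl pinacol boronate F2. Suzuki–Miyaura coupling of F1 with F2 (Pd(PPh3)4, aq. K3PO4, THF, 23 °C) should come back to the route at 32.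

2. Step 17. The vinylallene may follow other π-acid pathways (Nazarov-type cyclisation), and gold-assisted ionisation of the product may erode the C8 configuration. Fallback: the dihydrofuran is made by the classical 5,6-epoxide-to-5,8-furanoid rearrangement. From 20, Horner–Wadsworth–Emmons olefination with 26 (LiHMDS, THF) gives the C15 epoxy dienoate F3, and DIBAL-H reduction gives the C15 epoxy dienol F4. A trace of acid (PPTS, CH2Cl2, 0 °C) should rearrange F4 to the furanoid as a pair of C8 epimers, from which 24 is separated by chromatography, rejoining the route at 24.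

3. Step 22. Addition of the chromium carbenoid to the deactivated, hindered trienal may be slow, with erosion of E selectivity and Lewis-acid damage to the allylic ether during long reaction times. Fallback: from 29, Colvin homologation (lithiated trimethylsilyldiazomethane, THF, −78 °C → rt) gives the C21 trienyne F5. Hydrozirconation (Cp2Zr(H)Cl, THF, 23 °C) followed by I2 at 0 °C places iodine on the terminal carbon by syn addition and should return to the route at 30.

**Further compounds**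

F1 | step 23 | (1E,3E,5E,7E,9E)-1-iodo-2,6,10,14-tetramethylpentadeca-1,3,5,7,9,13-hexaene | CC(C)=CCC/C(C)=C/C=C/C(C)=C/C=C/C(C)=C/I
F2 | step 23 | 2-[(1E,3E,5E,7E)-8-[(2S,6S,7aR)-6-[(tert-butyldimethylsilyl)oxy]-4,4,7a-trimethyl-2,4,5,6,7,7a-hexahydro-1-benzofuran-2-yl]-4-methylnona-1,3,5,7-tetraen-1-yl]-4,4,5,5-tetramethyl-1,3,2-dioxaborolane | CC1(C)OB(/C=C/C=C(C)/C=C/C=C(\C)[C@@H]2C=C3C(C)(C)C[C@H](O[Si](C)(C)C(C)(C)C)C[C@@]3(C)O2)OC1(C)C
F3 | step 17 | ethyl (2E,4E)-5-[(1S,4S,6R)-4-[(tert-butyldimethylsilyl)oxy]-2,2,6-trimethyl-7-oxabicyclo[4.1.0]heptan-1-yl]-3-methylpenta-2,4-dienoate | CCOC(=O)/C=C(C)/C=C/[C@@]12O[C@]1(C)C[C@@H](O[Si](C)(C)C(C)(C)C)CC2(C)C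
F4 | step 17 | (2E,4E)-5-[(1S,4S,6R)-4-[(tert-butyldimethylsilyl)oxy]-2,2,6-trimethyl-7-oxabicyclo[4.1.0]heptan-1-yl]-3-methylpenta-2,4-dien-1-ol | OC/C=C(C)/C=C/[C@@]12O[C@]1(C)C[C@@H](O[Si](C)(C)C(C)(C)C)CC2(C)C
F5 | step 22 | tert-butyl{[(2S,6S,7aR)-2-[(2E,4E,6E)-6-methylnona-2,4,6-trien-8-yn-2-yl]-4,4,7a-trimethyl-2,4,5,6,7,7a-hexahydro-1-benzofuran-6-yl]oxy}dimethylsilane | C#C/C=C(C)/C=C/C=C(\C)[C@@H]1C=C2C(C)(C)C[C@H](O[Si](C)(C)C(C)(C)C)C[C@@]2(C)O1
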